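**Strategy.** The C2 stereocentre of ring C bears O1 and sits β to the C4 ketone, so the C2–C3 bond is disconnected as an aldol bond and O1–C8a as an aryl ether closed afterwards. The key step, a titanium–BINOL-catalysed Mukaiyama aldol addition, joins the ring A and ring B halves and sets C2 in one operation, in an open chain without a phenol that cannot equilibrate through a chalcone. Its precursor is the trimethylsilyl enol ether of 2-bromo-4,6-dimethoxyacetophenone, the bromine marking the future C8a. The ketone is then reduced so that the basic copper-catalysed ring closure meets no enolisable β-hydroxy ketone, and is restored in the last step.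

Key step: step 3

Assumption: the titanium–(S)-BINOL complex is taken to direct attack to the Si face of the aromatic aldehyde, the usual sense for this catalyst family; the configuration of 7 is to be checked before it is carried on, and (R)-BINOL would be used in the same step if the opposite sense were found.

**Route**

Step 1
Reactants: 1 1-bromo-3,5-dimethoxybenzene; 2 acetyl chloride
Product: 3 1-(2-bromo-4,6-dimethoxyphenyl)ethan-1-one
Conditions: AlCl3 (1.2 equiv), CH2Cl2, 0 °C
Reagents that add atoms: none
Why: Friedel–Crafts acylation, in which the acetylium–AlCl3 electrophile should attack C2 of 1 (para to one methoxy group, ortho to the other) in preference to C4 between the two methoxy groups, while the low temperature and near-stoichiometric AlCl3 should spare the methoxy group ortho to the new carbonyl from cleavage.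

Step 2
Reactants: 3 1-(2-bromo-4,6-dimethoxyphenyl)ethan-1-one
Product: 4 {[1-(2-bromo-4,6-dimethoxyphenyl)ethenyl]oxy}trimethylsilane
Conditions: TMSOTf (1.2 equiv), Et3N (1.5 equiv), CH2Cl2, 0 °C; non-aqueous work-up (pentane, filtration)
Reagents that add atoms: trimethylsilyl trifluoromethanesulfonate, C[Si](C)(C)OS(=O)(=O)C(F)(F)F
Why: Silyl enol ether formation by soft enolisation with a silyl triflate and an amine base; the methyl group is the only enolisable position, so a single enol silane should result, and neither the aryl bromide nor the methyl ethers react.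

Step 3
Reactants: 4 {[1-(2-bromo-4,6-dimethoxyphenyl)ethenyl]oxy}trimethylsilane; 5 2,3,4-trimethoxybenzaldehyde
Product: 7 (3S)-1-(2-bromo-4,6-dimethoxyphenyl)-3-hydroxy-3-(2,3,4-trimethoxyphenyl)propan-1-one, via trimethylsilyl ether of the aldol 6 (not isolated)
Conditions: (S)-BINOL (20 mol%), Ti(OiPr)4 (20 mol%), 4 Å MS, Et2O, −20 °C; then aq. citric acid, THF, 0 °C
Reagents that add atoms: none
Why: The (S)-binaphtholate complex of tetravalent titanium, formed from Ti(OiPr)4 and (S)-BINOL, binds the aldehyde oxygen of 5, the CH2 terminus of enol silane 4 attacks the activated carbonyl through an open transition state, and transfer of the trimethylsilyl group to the aldolate oxygen releases the catalyst and leaves silyl ether 6, which is hydrolysed to 7 under weakly acidic conditions at 0 °C. The closest known reaction type is the BINOL–titanium-catalysed Mukaiyama aldol addition of enol silanes to aromatic aldehydes. No ring is closed; the step forms only the bond that becomes C2–C3 of ring C. The new carbinol centre is under catalyst control alone: the (S)-ligand should block the Re face of the bound aldehyde, so that Si-face attack gives the (S) alcohol. The step needs enantioface selectivity and must not dehydrate the adduct; the unsubstituted nucleophilic carbon of 4 excludes any diastereomer question, and the absence of a free phenol together with the cold, non-basic medium leaves no easy path to the chalcone. The trimethylsilyl group is kept on the enol ether because its fast transfer is what turns the catalyst over.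

Step 4
Reactants: 7 (3S)-1-(2-bromo-4,6-dimethoxyphenyl)-3-hydroxy-3-(2,3,4-trimethoxyphenyl)propan-1-one
Product: 8 (3S)-1-(2-bromo-4,6-dimethoxyphenyl)-3-(2,3,4-trimethoxyphenyl)propane-1,3-diol (both C1 epimers)
Conditions: NaBH4, MeOH/THF, 0 °C; neutral work-up
Reagents that add atoms: none
Why: Sodium borohydride reduction of the aryl ketone, in which hydride addition at 0 °C should outrun retro-aldol cleavage, the C3 carbinol centre is not involved, and the new C1 centre may form as either epimer because it returns to a ketone in step 6.

Step 5
Reactants: 8 (3S)-1-(2-bromo-4,6-dimethoxyphenyl)-3-(2,3,4-trimethoxyphenyl)propane-1,3-diol (both C1 epimers)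
Product: 9 (2S)-5,7-dimethoxy-2-(2,3,4-trimethoxyphenyl)-3,4-dihydro-2H-chromen-4-ol (both C4 epimers)
Conditions: CuI (10 mol%), 1,10-phenanthroline (20 mol%), Cs2CO3 (2 equiv), toluene, 110 °C
Reagents that add atoms: none
Why: Intramolecular Ullmann-type copper-catalysed O-arylation, in which only the C3 alkoxide can reach the brominated carbon through a six-membered ring (the C1 hydroxyl would have to close a four-membered ring), the C3–O bond is never broken so the (S) configuration is retained, and with the ketone reduced the carbonate base finds no acidic α-hydrogen for dehydration, retro-aldol cleavage or ring opening of the product.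

Step 6
Reactants: 9 (2S)-5,7-dimethoxy-2-(2,3,4-trimethoxyphenyl)-3,4-dihydro-2H-chromen-4-ol (both C4 epimers)
Product: 10 (2S)-5,7-dimethoxy-2-(2,3,4-trimethoxyphenyl)-2,3-dihydro-4H-chromen-4-one
Conditions: Dess–Martin periodinane (1.3 equiv), pyridine, CH2Cl2, 0 °C to rt
Reagents that add atoms: none
Why: Dess–Martin oxidation of the secondary benzylic alcohol, in which both C4 epimers converge on the ketone under buffered, non-basic conditions, so the flavanone should not open to the 2'-hydroxychalcone and C2 stays (S).

**Compound list**

1 | 1-bromo-3,5-dimethoxybenzene | COc1cc(Br)cc(OC)c1 | starting material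
2 | acetyl chloride | CC(Cl)=O | starting material
3 | 1-(2-bromo-4,6-dimethoxyphenyl)ethan-1-one | CC(=O)c1c(Br)cc(OC)cc1OC | intermediate
4 | {[1-(2-bromo-4,6-dimethoxyphenyl)ethenyl]oxy}trimethylsilane | C=C(O[Si](C)(C)C)c1c(Br)cc(OC)cc1OC | intermediate
5 | 2,3,4-trimethoxybenzaldehyde | COc1ccc(C=O)c(OC)c1OC | starting material
6 | (3S)-1-(2-bromo-4,6-dimethoxyphenyl)-3-(2,3,4-trimethoxyphenyl)-3-[(trimethylsilyl)oxy]propan-1-one | C[Si](C)(C)O[C@H](c1ccc(OC)c(OC)c1OC)CC(=O)c1c(Br)cc(OC)cc1OC | intermediate (not isolated)
7 | (3S)-1-(2-bromo-4,6-dimethoxyphenyl)-3-hydroxy-3-(2,3,4-trimethoxyphenyl)propan-1-one | O[C@H](c1ccc(OC)c(OC)c1OC)CC(=O)c1c(Br)cc(OC)cc1OC | intermediate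
8 | (3S)-1-(2-bromo-4,6-dimethoxyphenyl)-3-(2,3,4-trimethoxyphenyl)propane-1,3-diol, both C1 epimers | O[C@H](c1ccc(OC)c(OC)c1OC)CC(O)c1c(Br)cc(OC)cc1OC | intermediate
9 | (2S)-5,7-dimethoxy-2-(2,3,4-trimethoxyphenyl)-3,4-dihydro-2H-chromen-4-ol, both C4 epimers | COc1cc(OC)c2c(c1)O[C@H](c1ccc(OC)c(OC)c1OC)CC2O | intermediate
10 | (2S)-5,7-dimethoxy-2-(2,3,4-trimethoxyphenyl)-2,3-dihydro-4H-chromen-4-one | COc1cc(OC)c2c(c1)O[C@H](c1ccc(OC)c(OC)c1OC)CC2=O | target

**Step count**

Total steps: 6. Longest linear sequence: 6 steps (1 → 3 → 4 → 7 → 8 → 9 → 10).

**Steps most likely to fail**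

Step 3 (key step). The addition may turn over slowly because a ketone-derived enol silane of modest nucleophilicity meets an electron-rich aldehyde on a mild Lewis acid. The ortho methoxy group of the aldehyde may also chelate titanium and erode facial selectivity, and the enol silane may hydrolyse before it reacts. The fallback sets out from 3 and 5 and comes back at 7:
- Claisen–Schmidt condensation (KOH, EtOH, rt) should give the chalcone (E)-1-(2-bromo-4,6-dimethoxyphenyl)-3-(2,3,4-trimethoxyphenyl)prop-2-en-1-one F1.
- Enantioselective copper-catalysed conjugate borylation (CuCl, NaOtBu, a Josiphos-type ferrocenyl diphosphine of the enantiomeric series that delivers the (S)-boronate, B2pin2, MeOH, THF, rt) should give (3S)-1-(2-bromo-4,6-dimethoxyphenyl)-3-(4,4,5,5-tetramethyl-1,3,2-dioxaborolan-2-yl)-3-(2,3,4-trimethoxyphenyl)propan-1-one F2.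
- Oxidation of the C–B bond with retention (NaBO3·4H2O, THF/H2O, rt) should give 7.

Step 5. Oxidative addition to the aryl bromide may be sluggish at the copper centre, protodebromination may compete at 110 °C, and the neighbouring C1 hydroxyl may hold the copper unproductively. The fallback sets out from 8 and comes back at 9. It replaces thermal copper catalysis by light-driven nickel catalysis at room temperature (NiCl2·glyme, 4,4'-di-tert-butyl-2,2'-bipyridine, Ir[dF(CF3)ppy]2(dtbbpy)PF6, quinuclidine, K2CO3, MeCN, blue LEDs). The aryl ether is then formed by reductive elimination from an aryl nickel alkoxide under mildly basic conditions; this fallback makes no compound beyond those already listed (F0).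

Step 1. Acylation may occur at the ring position between the two methoxy groups, or AlCl3 may cleave the methoxy group ortho to the new ketone. The fallback sets out from 1 and comes back at 3:
- Vilsmeier–Haack formylation (POCl3, DMF, then aq. NaOAc), whose regiochemistry on this arene is established, should give 2-bromo-4,6-dimethoxybenzaldehyde F3.
- Grignard addition (MeMgBr, THF, 0 °C) should give racemic 1-(2-bromo-4,6-dimethoxyphenyl)ethan-1-ol F4.
- Dess–Martin oxidation (CH2Cl2, rt) should give 3.

**Further compounds**

F1 | step 3 | (E)-1-(2-bromo-4,6-dimethoxyphenyl)-3-(2,3,4-trimethoxyphenyl)prop-2-en-1-one | COc1ccc(/C=C/C(=O)c2c(Br)cc(OC)cc2OC)c(OC)c1OC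
F2 | step 3 | (3S)-1-(2-bromo-4,6-dimethoxyphenyl)-3-(4,4,5,5-tetramethyl-1,3,2-dioxaborolan-2-yl)-3-(2,3,4-trimethoxyphenyl)propan-1-one | CC1(C)OB(OC1(C)C)[C@H](c1ccc(OC)c(OC)c1OC)CC(=O)c1c(Br)cc(OC)cc1OC
F0 | step 5 | none | none
F3 | step 1 | 2-bromo-4,6-dimethoxybenzaldehyde | COc1cc(Br)c(C=O)c(OC)c1
F4 | step 1 | 1-(2-bromo-4,6-dimethoxyphenyl)ethan-1-ol (racemic) | CC(O)c1c(Br)cc(OC)cc1OC
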